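A small charge of starting material meets a gas that dissolves over minutes, and it has several ways to go. It slips into a dormant form and back, pairs with itself to homo dimer, and with dissolved gas gives target, which dissolved gas carries on to over-reacted product.

starting material 0.050 M; gas phase 18 mM (held); time 80 min

* target at 80 min, in percent of the starting material charged
* concentration of dissolved gas in solution at 80 min, in percent of saturation

- in percentages every species weighs as the starting material in it: one homo dimer counts as two
- a doubled species enters its step squared and goes two at a time
- at the start none of the gas is dissolved
- run time (flask): 80 min

    gas phase ⇌ dissolved gas, rate k1*(csat - [dissolved gas]) (k1 = 0.21 min⁻¹, csat = 18 mM)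
    starting material + dissolved gas → target (k2 = 1.5 M⁻¹ min⁻¹)
    dissolved gas + target → over-reacted product (k3 = 0.12 M⁻¹ min⁻¹)
    starting material ⇌ dormant form (K4 = 6.3, k4 = 0.071 min⁻¹)
    2 starting material → homo dimer (k5 = 0.65 M⁻¹ min⁻¹)

**Does the gas arrive in time?** Yes. The gap to saturation has a half-life of 3.30 min, shorter than the 9.2 min half-life of dissolved gas by the step to target alone, with starting material as charged, so I put c(dissolved gas) at 18 mM for the later run.

**How does starting material then leave?** Homo dimer aside, it goes to dormant form at 0.071 min⁻¹ and to target at 0.0270 min⁻¹, a pseudo-first-order constant. Dormant form returns at 0.0113 min⁻¹.

**So what is c(starting material)/c(dormant form)?** My first answer is the equilibrium value, 0.159, reached with a relaxation half-life of 8.43 min.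

**But doesn't the gas pull on that equilibrium?** It does, and the pull of 0.0270 min⁻¹ is faster than the return of 0.0113 min⁻¹, so I go round again. Leaving homo dimer aside, what dormant form returns must now cover both exits from starting material. This gives the held ratio, the return rate constant over the sum of both exit constants: 0.115.

**And the yield?** My hand stops there. I commit to the ratio and give no yield.

The forecast gives y 20% (from 17% to 23%) and sat 97.6% (from 96.5% to 98.5%), with target growing slowly “from the small free pool released by the dormant reservoir”.

The simulation gives y 20.0% and sat 97.7%, both inside those ranges.

In this flask, by 8.00 min, starting material had fallen to 38.2% while dormant form reached 33.9% and homo dimer 22.2%, with dissolved gas at 73.1% of saturation. From 40.0 min to 80.0 min in this flask, dormant form sank from 49.3% to 44.0% as target rose from 15.6% to 20.0%. The reading of c(starting material)/c(dormant form) in this flask at 80.0 min is 0.116, against the held ratio of 0.115 and the equilibrium 0.159. The same flask charged with 0.020 M of starting material reads 0.117 at 80.0 min, with homo dimer at 14.3% and target at 24.8%.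

(The constants used here were set for the occasion.)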